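## Structural features

The target 24 is a (2S)-flavanone: benzo ring A carries a single hydroxyl at C7, pyranone ring C holds the ketone C4 and the stereocentre C2, and C2 is bonded to C6' of ring B. Ring B is fused through C4a'–C8a' to a 2,2-dimethyl-3-hydroxydihydropyran (ring D) and has a hydroxyl on C8' beside the ring oxygen O1', so the right-hand half is a 2,2-dimethylchromane-3,8-diol. The two stereocentres, C2 (S) and C3' (S), lie on opposite sides of ring B and cannot relay to each other, so each needs its own reagent control. C2 is the fragile point: it is benzylic, para to O1' through ring B, and β to the ketone, so base opens ring C by E1cB to the 2'-hydroxychalcone and acid can ionise the C2–O1 bond, and either path scrambles C2. The free 8'-hydroxyl makes ring B an oxidation-prone catechol monoether and the tertiary alkyl aryl ether of ring D is acid-sensitive, which argues for benzyl ethers removed last under near-neutral hydrogenolysis. Ring A has no oxygen on C5, so C5 is free to hold a traceless control element. The real difficulty is to attach ring A to a C2 stereocentre already in place without passing through the enone; the feature used is that O1 (on C8a) and the acyl carbon C4 (on C4a) sit on adjacent carbons of ring A, so one aryne C4a≡C8a can accept both from a C2–C3–C4 chain.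

## Logic of the disconnections

24 ⇒ 23. The three O–CH2Ph bonds (on O7, O8', O3') are cut and C5–H is traded for C5–Cl. The benzyl groups mask every hydroxyl that could compete as a nucleophile, and the chlorine is the regiocontrol element of the ring-forming step. All four fall in one reduction, so the protection costs no separate step. The forward step must cleave an aryl C–Cl bond and three benzyl ethers without reducing the ketone, without hydrogenolysing the benzylic C2–O1 bond, and without a base strong enough to open ring C.

23 ⇒ 13 + 19 (through 20, 21 and 22). O1–C8a and C4–C4a are cut. The two bonds end on neighbouring carbons of ring A, so the synthon for ring A is aryne 21 and the partner is a chain that has C2 with its oxygen and C4 as an acyl carbon. This is the largest simplification of the route: ring C is closed, ring A is attached, and the C2–O bond is carried in intact. The forward step needs the oxygen to be a proton-free alkoxide (20), attack at C8a rather than C4a, and acyl capture of the aryl anion faster than protonation or chloride loss. It also needs the new C4 to stay masked until the base is quenched, which is why the tetrahedral adduct 22 is planned.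

13 ⇒ 12. The acyl C–N bond is exchanged for the acyl C–OMe bond. Used directly, 12 would release methoxide in the annulation, and a strong base next to 23 would enolise C3 and open ring C. With 13 the leaving group stays on C4 until work-up. The price is one step, and the forward aminolysis must not trigger retro-aldol cleavage.

12 ⇒ 10 + 11. The C2–C3 bond is cut. An acetate aldol sets C2 at the moment the chain is made and reduces the problem to an aromatic aldehyde. The forward step must be catalyst-controlled, because C3' is too remote to bias the aldehyde faces.

10 ⇒ 8 ⇒ 7. The C6'–CHO bond is cut back to C6'–Br and the O3'–benzyl bond is cut. The halogen is a robust placeholder for the formyl carbon through the oxidation and reduction steps, and the benzyl group on O3' is needed because a free secondary hydroxyl would add to the aryne. The forward steps need bromine–lithium exchange to outrun benzylic deprotonation.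

7 ⇒ 6 ⇒ 5. C4'–H is traced back to a C4'–O bond, and both oxirane C–O bonds are then cut to the C3'=C4' alkene. A cis-disubstituted, aryl-conjugated alkene in a 2,2-dimethylchromene is the substrate type for which catalytic asymmetric epoxidation is most selective. The forward sequence needs hydride to enter only at benzylic C4', so that the C3'–O bond and its configuration stay.

5 ⇒ 4 ⇒ 2 + 3, and 2 ⇒ 1. C4a'–C4' (sigmatropic) and O1'–C2' are cut, then C6'–Br. Ring D with its gem-dimethyl group comes from a five-carbon propargylic chloride and a phenol. The forward bromination must go para to the free hydroxyl, and the rearrangement can only use the one open ortho position.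

19 ⇒ 16 ⇒ 15 ⇒ 14. The S–O bond of the triflate and the C–Si bond are cut (the latter traced to O–Si plus C–Br), then C–Br and C–Cl. Placing silicon where bromine was removes any competition between directing groups. The forward halogenations must both go ortho to the hydroxyl, which the blocked para position and amine catalysis favour.

## Other disconnections considered

Alternative 1: Ring B is cut at C4a'–C5' and C8a'–C8', so the benzene ring is not bought as a phenol but built onto ring D.
- Forward key step: the trimethylsilyl ketene acetal A3 of the (S)-silyloxy lactone A2 would add as an electron-rich dienophile across C6 and C3 of the electron-poor bromopyrone ester A1. The bridged adduct would lose CO2 and then trimethylsilanol to give the chromane ester A4.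
- In favour: the 6',8'-pattern of ring B follows from the polarity match of the cycloaddition, not from the para-selectivity of an aromatic bromination. The C6' carbon is present as an ester from the start, so no halogen–lithium exchange is needed. No oxygen is placed on C4' only to be removed. On these three points the alternative is the better of the two.
- Against: A2 must be closed onto the tertiary hydroxyl while the secondary one is silylated (the free dihydroxy acid would prefer the five-membered lactone), which costs several steps. Aromatisation could also expel the ring oxygen instead of silanol and so open ring D. After the key step A4 still needs bromine on C8' turned into a benzyloxy group, the silyl ether exchanged for a benzyl ether (a silyl ether cannot sit in a fluoride-triggered aryne step), and the ester reduced to reach 10.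
- Comparison: structurally it addresses only rings B and D and leaves C2 and ring C to be solved anyway. Mechanistically it is a known reaction class, whereas the chosen key step is not. In step count it is expected to be clearly longer to 10 than the seven steps used here.

Alternative 2: The cut is the C3'–O bond together with a C4'–O bond that the target does not contain.
- Forward key step: a chiral (salen)MnCl complex (trivalent manganese) with NaOCl transfers oxygen to C3'=C4' of chromene 5 to give epoxide A5, which is the same structure as 6. Hydride then removes the benzylic oxygen.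
- In favour: this is the most reliable enantioselective reaction available for this skeleton, catalytic and with a cheap oxidant, and the oxirane oxygen on C3' is exactly the one the target keeps. In precedent and predictability it is better than the aryne annulation.
- Against: it needs two steps for one stereocentre and a regioselective reductive opening. It also says nothing about C2, the centre that is actually at risk.
- Comparison: this disconnection does not compete with the chosen one; it is contained in it as steps 4 and 5, so step economy for ring D is identical. A plan that made it the strategic step would have to build ring C by conventional chalcone cyclisation, which passes through the enone and exposes C2 to the equilibration the chosen plan avoids, or by conjugate arylation of a chromone. The chosen plan accepts a less certain key step in exchange for forming ring C without ever breaking the C2–O bond.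

Alternative 3: The cut is C4a'–C4'.
- Forward key step: the aryl epoxy ether A6 (from 4 by semi-hydrogenation and epoxidation) would be activated by BF3·OEt2 or by hexafluoroisopropanol as solvent. The ring B carbon ortho to the ether oxygen would attack the terminal CH2 in a 6-endo Friedel–Crafts closure to give A7, the same structure as 7.
- In favour: it is redox-economic (C4' is made directly as CH2), uses no hydride near the aryl bromide, and can be run without a metal. The C3' centre is not touched in the ring closure. On redox economy it is better than the chosen route, and on retention of C3' it is its equal.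
- Against: the alkene that leads to A6 is terminal and monosubstituted, a poor substrate for direct asymmetric epoxidation. Enantiopure A6 would therefore come from hydrolytic kinetic resolution with a chiral (salen)Co(OAc) complex (trivalent cobalt), at the cost of half the material, or from a longer dihydroxylation sequence. The attacking carbon is activated only by a twisted tertiary alkoxy group and is meta to both the benzyloxy group and bromine, so forcing acid may be needed. Forcing acid invites ionisation of the tertiary C–O bond, Meinwald rearrangement of the epoxide, or 5-exo closure.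
- Comparison: the route from 4 to the chromanol would take four steps against three here, with a resolution in place of a direct catalytic asymmetric step. Like Alternative 2 it leaves C2 and ring C untouched, so it could replace steps 3 to 5 but not the key step.

Key step: step 13

Remark on stereodescriptors: (S) at the carbinol carbon of 12 and 13 corresponds to (2S) in 23 and 24, because the C–O bond is kept and the priority order O > aryl > CH2 is the same throughout.

Assumption: silyl ketene acetal 11 is a catalogue reagent and is bought; making it from methyl acetate (LDA, TBSCl) would add one step.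

## Route

Step 1
Reactants: 1 2-benzyloxyphenol
Product: 2 2-benzyloxy-4-bromophenol
Conditions: NBS, MeCN, 0 °C
Reagents that add atoms: N-bromosuccinimide, O=C1CCC(=O)N1Br
Why: Electrophilic aromatic bromination; the free hydroxyl is the stronger donor, so bromine should enter para to it (C4) and not para to the benzyloxy group.

Step 2
Reactants: 2 2-benzyloxy-4-bromophenol; 3 3-chloro-3-methylbut-1-yne
Product: 4 2-benzyloxy-4-bromo-1-[(2-methylbut-3-yn-2-yl)oxy]benzene
Conditions: CuCl2·2H2O (cat.), DBU, MeCN, 0 °C
Reagents that add atoms: none
Why: Copper-catalysed propargylic substitution through a copper acetylide gives the tertiary aryl propargyl ether that a plain Williamson reaction at a tertiary chloride would not.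

Step 3
Reactants: 4 2-benzyloxy-4-bromo-1-[(2-methylbut-3-yn-2-yl)oxy]benzene
Product: 5 8-benzyloxy-6-bromo-2,2-dimethyl-2H-chromene
Conditions: N,N-diethylaniline, 180 °C
Reagents that add atoms: none
Why: Aromatic propargyl Claisen rearrangement to the only free ortho position, then tautomerisation, 1,5-hydrogen shift and oxa-6π electrocyclisation close ring D as the chromene.

Step 4
Reactants: 5 8-benzyloxy-6-bromo-2,2-dimethyl-2H-chromene
Product: 6 (3S,4S)-8-benzyloxy-6-bromo-3,4-epoxy-2,2-dimethylchromane
Conditions: (S,S)-[N,N'-bis(3,5-di-tert-butylsalicylidene)cyclohexane-1,2-diaminato]MnCl (3 mol%), aq. NaOCl (pH 11.3), 4-phenylpyridine N-oxide, CH2Cl2, 0 °C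
Reagents that add atoms: sodium hypochlorite, [Na+].[O-]Cl
Why: Jacobsen–Katsuki epoxidation; 2,2-dimethylchromenes are the best substrate class for this catalyst, and the (S,S)-complex should deliver oxygen to the face that gives (3S,4S). C3' is the centre that is kept.

Step 5
Reactants: 6 (3S,4S)-8-benzyloxy-6-bromo-3,4-epoxy-2,2-dimethylchromane
Product: 7 (3S)-8-benzyloxy-6-bromo-2,2-dimethylchroman-3-ol
Conditions: LiAlH4, THF, 0 °C; H2O, aq. NaOH
Reagents that add atoms: none
Why: SN2 hydride opening of the epoxide at C4', which is benzylic and not shielded by the quaternary C2'; the C3'–O bond is untouched, so (3S) is kept. The aryl bromide and the benzyl ether should be inert at 0 °C.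

Step 6
Reactants: 7 (3S)-8-benzyloxy-6-bromo-2,2-dimethylchroman-3-ol
Product: 8 (3S)-3,8-bis(benzyloxy)-6-bromo-2,2-dimethylchromane
Conditions: NaH, BnBr, Bu4NI (cat.), DMF, 0 °C → rt
Reagents that add atoms: benzyl bromide, BrCc1ccccc1
Why: Williamson etherification; the benzyl group keeps the secondary hydroxyl from adding to the aryne later and falls in the final hydrogenolysis.

Step 7
Reactants: 8 (3S)-3,8-bis(benzyloxy)-6-bromo-2,2-dimethylchromane
Product: 10 (3S)-3,8-bis(benzyloxy)-2,2-dimethylchromane-6-carbaldehyde, via aryllithium 9 (not isolated)
Conditions: n-BuLi, THF, −78 °C; DMF, −78 → 0 °C; H2O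
Reagents that add atoms: N,N-dimethylformamide, CN(C)C=O
Why: Bromine–lithium exchange followed by formylation with DMF; at −78 °C the exchange is much faster than benzylic or ortho deprotonation.

Step 8
Reactants: 10 (3S)-3,8-bis(benzyloxy)-2,2-dimethylchromane-6-carbaldehyde; 11 1-(tert-butyldimethylsilyloxy)-1-methoxyethene
Product: 12 methyl (3S)-3-[(3S)-3,8-bis(benzyloxy)-2,2-dimethylchroman-6-yl]-3-hydroxypropanoate
Conditions: SiCl4, (S,S)-bis(phosphoramide) from N,N'-dimethyl-1,1'-binaphthyl-2,2'-diamine with a pentamethylene linker (5 mol%), CH2Cl2, −78 °C; cold aq. NaHCO3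
Reagents that add atoms: none
Why: Lewis-base-catalysed, SiCl4-mediated Mukaiyama aldol through an open transition state on a chiral trichlorosilyl cation–aldehyde complex, a reaction type that suits electron-rich aromatic aldehydes. The new centre is set by the catalyst: (S) requires attack on the Si face, and the (S,S)-catalyst is specified on the premise that the (R,R)-form directs ketene acetals to the Re face of aryl aldehydes. The hand is to be confirmed on the first batch by Mosher ester analysis.

Step 9
Reactants: 12 methyl (3S)-3-[(3S)-3,8-bis(benzyloxy)-2,2-dimethylchroman-6-yl]-3-hydroxypropanoate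
Product: 13 (3S)-3-[(3S)-3,8-bis(benzyloxy)-2,2-dimethylchroman-6-yl]-3-hydroxy-N-methoxy-N-methylpropanamide
Conditions: MeNHOMe·HCl, i-PrMgCl, THF, −20 → 0 °C; aq. NH4Cl
Reagents that add atoms: N,O-dimethylhydroxylamine hydrochloride, CNOC.Cl
Why: Weinreb aminolysis of the ester by the chloromagnesium amide; excess reagent holds the free hydroxyl as a magnesium alkoxide, which is not prone to retro-aldol at this temperature, and no bond at the stereocentre is touched.

Step 10
Reactants: 14 4-benzyloxyphenol
Product: 15 4-benzyloxy-2-chlorophenol
Conditions: SO2Cl2, i-Bu2NH (cat.), toluene, 0 °C → rt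
Reagents that add atoms: sulfuryl chloride, O=S(=O)(Cl)Cl
Why: Amine-catalysed ortho-chlorination of a phenol; the chlorinating species is delivered through a hydrogen bond to the hydroxyl, and the para position is blocked.

Step 11
Reactants: 15 4-benzyloxy-2-chlorophenol
Product: 16 4-benzyloxy-2-bromo-6-chlorophenol
Conditions: NBS, i-Pr2NH (cat.), CH2Cl2, 0 °C
Reagents that add atoms: N-bromosuccinimide, O=C1CCC(=O)N1Br
Why: Amine-catalysed ortho-bromination of the phenol at the one remaining position next to the hydroxyl.

Step 12
Reactants: 16 4-benzyloxy-2-bromo-6-chlorophenol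
Product: 19 4-benzyloxy-2-chloro-6-(trimethylsilyl)phenyl trifluoromethanesulfonate, via aryl silyl ether 17 (not isolated), via lithium phenoxide 18 (not isolated)
Conditions: HMDS, THF, reflux; evaporate; n-BuLi, THF, −100 → −80 °C; Tf2O, −100 → −78 °C
Reagents that add atoms: hexamethyldisilazane, C[Si](C)(C)N[Si](C)(C)C; trifluoromethanesulfonic anhydride, O=S(=O)(C(F)(F)F)OS(=O)(=O)C(F)(F)F
Why: O-silylation, bromine–lithium exchange, anionic 1,3-shift of silicon from oxygen to carbon (retro-Brook) and O-triflation in one flask; silicon ends where bromine was, so the regiochemistry does not depend on competing directing groups.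

Step 13
Reactants: 13 (3S)-3-[(3S)-3,8-bis(benzyloxy)-2,2-dimethylchroman-6-yl]-3-hydroxy-N-methoxy-N-methylpropanamide; 19 4-benzyloxy-2-chloro-6-(trimethylsilyl)phenyl trifluoromethanesulfonate
Product: 23 (2S)-7-benzyloxy-5-chloro-2-[(3S)-3,8-bis(benzyloxy)-2,2-dimethylchroman-6-yl]chroman-4-one, via sodium alkoxide 20 (not isolated), via aryne 21 (not isolated), via hemiaminal alkoxide 22 (not isolated)
Conditions: NaH, THF, 0 °C; then 19, CsF, 18-crown-6, THF, 0 °C → rt; AcOH, then pH 7 buffer, 0 °C
Reagents that add atoms: none
Why: Proposed new method: fluoride removes the trimethylsilyl group of 19 and triflate leaves to give aryne 21; the proton-free alkoxide 20 adds to C8a, and the aryl anion that appears on C4a attacks the amide carbonyl six atoms away in a 6-exo-trig addition that closes ring C, so that O1–C8a and C4–C4a form in one operation. The closest known reaction type is the fluoride-triggered annulation of arynes with methyl salicylates to xanthones (O-arylation, then capture of the aryl anion by the ester), and capture of such aryl anions by amide carbonyls is known from aryne insertions into amide C–N bonds; new here are a secondary aliphatic alkoxide as the oxygen partner and a stereocentre on the tether. The adduct is the hemiaminal alkoxide 22, which has no good leaving group and should keep C4 tetrahedral until the acetic acid quench, so neither methoxide nor a ketone enolate is present in the basic medium and E1cB opening of ring C to the chalcone has no entry. No stereocentre is created (the C4 centre of 22 disappears on hydrolysis) and C2 stays (S) because its C–O bond is never broken. The step needs oxygen to attack C8a and not C4a: the chlorine on C5 beside the triple bond polarises the aryne so that the nucleophile enters at the distal carbon and the charge develops next to the C–Cl bond, an effect expected to outweigh the weak opposite bias of the 7-benzyloxy group. It also needs ring closure to beat protonation of the aryl anion and loss of chloride from it, which is why the alkoxide is made with NaH (hydrogen leaves the flask), the medium is THF and not acetonitrile, and the electrophile is intramolecular.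

Step 14
Reactants: 23 (2S)-7-benzyloxy-5-chloro-2-[(3S)-3,8-bis(benzyloxy)-2,2-dimethylchroman-6-yl]chroman-4-one
Product: 24 (2S)-2-[(3S)-3,8-dihydroxy-2,2-dimethylchroman-6-yl]-7-hydroxychroman-4-one
Conditions: H2 (1 atm), 10% Pd/C, NaOAc, EtOAc–MeOH, rt
Reagents that add atoms: none
Why: Heterogeneous hydrogenolysis cleaves the three benzyl ethers and the aryl C–Cl bond, which the ortho carbonyl activates, in one operation. Sodium acetate takes up the HCl but is too weak a base to open ring C by retro-oxa-Michael reaction, so C2 should be kept; at 1 atm and room temperature the ketone and the benzylic C2–O1 bond are expected to survive.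

## Compound list

1 | 2-benzyloxyphenol | Oc1ccccc1OCc1ccccc1 | starting material
2 | 2-benzyloxy-4-bromophenol | Oc1ccc(Br)cc1OCc1ccccc1 | intermediate
3 | 3-chloro-3-methylbut-1-yne | CC(C)(Cl)C#C | starting material
4 | 2-benzyloxy-4-bromo-1-[(2-methylbut-3-yn-2-yl)oxy]benzene | C#CC(C)(C)Oc1ccc(Br)cc1OCc1ccccc1 | intermediate
5 | 8-benzyloxy-6-bromo-2,2-dimethyl-2H-chromene | CC1(C)Oc2c(OCc3ccccc3)cc(Br)cc2C=C1 | intermediate
6 | (3S,4S)-8-benzyloxy-6-bromo-3,4-epoxy-2,2-dimethylchromane | CC1(C)Oc2c(OCc3ccccc3)cc(Br)cc2[C@@H]2O[C@H]12 | intermediate
7 | (3S)-8-benzyloxy-6-bromo-2,2-dimethylchroman-3-ol | CC1(C)Oc2c(OCc3ccccc3)cc(Br)cc2C[C@@H]1O | intermediate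
8 | (3S)-3,8-bis(benzyloxy)-6-bromo-2,2-dimethylchromane | CC1(C)Oc2c(OCc3ccccc3)cc(Br)cc2C[C@@H]1OCc1ccccc1 | intermediate
9 | [(3S)-3,8-bis(benzyloxy)-2,2-dimethylchroman-6-yl]lithium | CC1(C)Oc2c(OCc3ccccc3)cc([Li])cc2C[C@@H]1OCc1ccccc1 | intermediate
10 | (3S)-3,8-bis(benzyloxy)-2,2-dimethylchromane-6-carbaldehyde | CC1(C)Oc2c(OCc3ccccc3)cc(C=O)cc2C[C@@H]1OCc1ccccc1 | intermediate
11 | 1-(tert-butyldimethylsilyloxy)-1-methoxyethene | COC(=C)O[Si](C)(C)C(C)(C)C | starting material
12 | methyl (3S)-3-[(3S)-3,8-bis(benzyloxy)-2,2-dimethylchroman-6-yl]-3-hydroxypropanoate | CC1(C)Oc2c(OCc3ccccc3)cc([C@@H](O)CC(=O)OC)cc2C[C@@H]1OCc1ccccc1 | intermediate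
13 | (3S)-3-[(3S)-3,8-bis(benzyloxy)-2,2-dimethylchroman-6-yl]-3-hydroxy-N-methoxy-N-methylpropanamide | CC1(C)Oc2c(OCc3ccccc3)cc([C@@H](O)CC(=O)N(C)OC)cc2C[C@@H]1OCc1ccccc1 | intermediate
14 | 4-benzyloxyphenol | Oc1ccc(OCc2ccccc2)cc1 | starting material
15 | 4-benzyloxy-2-chlorophenol | Oc1ccc(OCc2ccccc2)cc1Cl | intermediate
16 | 4-benzyloxy-2-bromo-6-chlorophenol | Oc1c(Br)cc(OCc2ccccc2)cc1Cl | intermediate
17 | (4-benzyloxy-2-bromo-6-chlorophenoxy)trimethylsilane | C[Si](C)(C)Oc1c(Br)cc(OCc2ccccc2)cc1Cl | intermediate
18 | lithium 4-benzyloxy-2-chloro-6-(trimethylsilyl)phenoxide | [Li+].[O-]c1c(Cl)cc(OCc2ccccc2)cc1[Si](C)(C)C | intermediate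
19 | 4-benzyloxy-2-chloro-6-(trimethylsilyl)phenyl trifluoromethanesulfonate | C[Si](C)(C)c1cc(OCc2ccccc2)cc(Cl)c1OS(=O)(=O)C(F)(F)F | intermediate
20 | sodium (1S)-1-[(3S)-3,8-bis(benzyloxy)-2,2-dimethylchroman-6-yl]-3-[methoxy(methyl)amino]-3-oxopropan-1-olate | [Na+].CC1(C)Oc2c(OCc3ccccc3)cc([C@@H]([O-])CC(=O)N(C)OC)cc2C[C@@H]1OCc1ccccc1 | intermediate
21 | 5-benzyloxy-3-chloro-1,2-didehydrobenzene | ClC1=CC(OCc2ccccc2)=CC#C1 | intermediate
22 | sodium (2S)-7-benzyloxy-2-[(3S)-3,8-bis(benzyloxy)-2,2-dimethylchroman-6-yl]-5-chloro-4-[methoxy(methyl)amino]chroman-4-olate (both C4 epimers) | [Na+].CC1(C)Oc2c(OCc3ccccc3)cc([C@@H]3CC([O-])(N(C)OC)c4c(Cl)cc(OCc5ccccc5)cc4O3)cc2C[C@@H]1OCc1ccccc1 | intermediate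
23 | (2S)-7-benzyloxy-5-chloro-2-[(3S)-3,8-bis(benzyloxy)-2,2-dimethylchroman-6-yl]chroman-4-one | CC1(C)Oc2c(OCc3ccccc3)cc([C@@H]3CC(=O)c4c(Cl)cc(OCc5ccccc5)cc4O3)cc2C[C@@H]1OCc1ccccc1 | intermediate
24 | (2S)-2-[(3S)-3,8-dihydroxy-2,2-dimethylchroman-6-yl]-7-hydroxychroman-4-one | CC1(C)Oc2c(O)cc([C@@H]3CC(=O)c4ccc(O)cc4O3)cc2C[C@@H]1O | target

## Step count and least certain steps

Total: 14 steps. Longest linear sequence: 11 steps (steps 1 to 9, then 13 and 14); the aryne precursor takes 3 steps (10 to 12).

Step 13 (key step, new method).
- What may go wrong: the aryl anion on C4a may capture a proton before it reaches the amide carbonyl, leaving an open aryl ether; this is the most likely failure because intermolecular proton sources (crown ether, traces of water) are hard to exclude. Alkoxide 20 may undergo retro-aldol cleavage before it meets an aryne, which would erode C2. Chloride may be lost from the ortho-chloroaryl anion. The alkoxide may attack sulfur of the triflate.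
- Fallback by known chemistry, from 8 back to the route at 24: bromine–lithium exchange on 8 and quenching with B(OiPr)3, then aqueous acid, would give [(3S)-3,8-bis(benzyloxy)-2,2-dimethylchroman-6-yl]boronic acid F1. O-Benzylation of commercial 7-hydroxy-4H-chromen-4-one (BnBr, K2CO3) would give 7-benzyloxy-4H-chromen-4-one F2. Asymmetric conjugate addition of F1 to F2 with Pd(OCOCF3)2 and a tert-butyl pyridine–oxazoline ligand (NH4PF6, water, 1,2-dichloroethane, 60 °C) is an established route to 2-arylchroman-4-ones and should give (2S)-7-benzyloxy-2-[(3S)-3,8-bis(benzyloxy)-2,2-dimethylchroman-6-yl]chroman-4-one F3. The (R)-ligand is the enantiomer expected to give (2S); the two possible outcomes are C2 epimers and can be told apart directly. Hydrogenolysis of F3 (H2, Pd/C, EtOAc–MeOH) then gives 24. This fallback needs neither chlorine nor 19.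

Step 8.
- What may go wrong: poor or reversed facial selectivity in the aldol, and acid-promoted ionisation at the para-alkoxybenzylic carbinol carbon during the SiCl4 work-up, which would racemise C2 before it is used.
- Fallback, from 10 back to the route at 13 (12 and step 9 are bypassed): addition of the lithium enolate of N-methoxy-N-methylacetamide (LDA, THF, −78 °C) to 10 gives, as a mixture of carbinol epimers, 3-[(3S)-3,8-bis(benzyloxy)-2,2-dimethylchroman-6-yl]-3-hydroxy-N-methoxy-N-methylpropanamide F4. Dess–Martin oxidation gives 3-[(3S)-3,8-bis(benzyloxy)-2,2-dimethylchroman-6-yl]-N-methoxy-N-methyl-3-oxopropanamide F5. Noyori–Ikariya transfer hydrogenation with RuCl[(S,S)-TsDPEN](p-cymene) in HCO2H–Et3N reduces the aryl ketone from the face that gives the (S)-alcohol, which is 13. The stereocentre is then set by reduction instead of by C–C bond formation, with a well-established sense.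

Step 12.
- What may go wrong: competing metalation at a benzylic CH2 by n-BuLi, or incomplete migration of silicon from oxygen to carbon, which would give triflate without the silyl group.
- Fallback, from 15 back to the route at 19: isopropyl isocyanate and Et3N convert 15 into 4-benzyloxy-2-chlorophenyl N-(propan-2-yl)carbamate F6. In-situ N-silylation (TMSOTf, TMEDA), carbamate-directed ortho-lithiation (n-BuLi, TMEDA, −78 °C) and TMSCl give, after acidic work-up, 4-benzyloxy-2-chloro-6-(trimethylsilyl)phenyl N-(propan-2-yl)carbamate F7. Cleavage of the carbamate with Et2NH and DBU in MeCN and triflation of the phenoxide in the same flask with PhNTf2 give 19. Here the silicon is placed by a directing group instead of by a halogen, at the cost of one more step and of a possible competing lithiation between chlorine and the benzyloxy group.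

Step 14.
- What may go wrong: incomplete cleavage of the C–Cl bond once the phenols are free, or, if the reduction is pushed, hydrogenolysis of the benzylic C2–O1 bond or reduction of the ketone.
- Fallback, from 23 back to the route at 24, separating the two tasks: hydrogenolysis without base (H2, Pd/C, EtOAc), where the aryl chloride is expected to react much more slowly than the benzyl ethers, gives (2S)-5-chloro-2-[(3S)-3,8-dihydroxy-2,2-dimethylchroman-6-yl]-7-hydroxychroman-4-one F8. The chlorine is then removed in a separate, buffered transfer hydrodechlorination (HCO2NH4, Pd/C, MeOH, rt) that is stopped as soon as F8 is consumed, to give 24. Any 24 already formed in the first stage is harmless.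

## Further compounds

F1 | step 13 | [(3S)-3,8-bis(benzyloxy)-2,2-dimethylchroman-6-yl]boronic acid | CC1(C)Oc2c(OCc3ccccc3)cc(B(O)O)cc2C[C@@H]1OCc1ccccc1
F2 | step 13 | 7-benzyloxy-4H-chromen-4-one | O=c1ccoc2cc(OCc3ccccc3)ccc12
F3 | step 13 | (2S)-7-benzyloxy-2-[(3S)-3,8-bis(benzyloxy)-2,2-dimethylchroman-6-yl]chroman-4-one | CC1(C)Oc2c(OCc3ccccc3)cc([C@@H]3CC(=O)c4ccc(OCc5ccccc5)cc4O3)cc2C[C@@H]1OCc1ccccc1
F4 | step 8 | 3-[(3S)-3,8-bis(benzyloxy)-2,2-dimethylchroman-6-yl]-3-hydroxy-N-methoxy-N-methylpropanamide (both carbinol epimers) | CC1(C)Oc2c(OCc3ccccc3)cc(C(O)CC(=O)N(C)OC)cc2C[C@@H]1OCc1ccccc1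
F5 | step 8 | 3-[(3S)-3,8-bis(benzyloxy)-2,2-dimethylchroman-6-yl]-N-methoxy-N-methyl-3-oxopropanamide | CC1(C)Oc2c(OCc3ccccc3)cc(C(=O)CC(=O)N(C)OC)cc2C[C@@H]1OCc1ccccc1
F6 | step 12 | 4-benzyloxy-2-chlorophenyl N-(propan-2-yl)carbamate | CC(C)NC(=O)Oc1ccc(OCc2ccccc2)cc1Cl
F7 | step 12 | 4-benzyloxy-2-chloro-6-(trimethylsilyl)phenyl N-(propan-2-yl)carbamate | CC(C)NC(=O)Oc1c(Cl)cc(OCc2ccccc2)cc1[Si](C)(C)C
F8 | step 14 | (2S)-5-chloro-2-[(3S)-3,8-dihydroxy-2,2-dimethylchroman-6-yl]-7-hydroxychroman-4-one | CC1(C)Oc2c(O)cc([C@@H]3CC(=O)c4c(Cl)cc(O)cc4O3)cc2C[C@@H]1O
A1 | alternative 1 | methyl 3-bromo-2-oxo-2H-pyran-5-carboxylate | COC(=O)C1=COC(=O)C(Br)=C1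
A2 | alternative 1 | (5S)-5-(tert-butyldimethylsilyloxy)-6,6-dimethyltetrahydro-2H-pyran-2-one | CC1(C)OC(=O)CC[C@@H]1O[Si](C)(C)C(C)(C)C
A3 | alternative 1 | tert-butyl{[(3S)-2,2-dimethyl-6-(trimethylsilyloxy)-3,4-dihydro-2H-pyran-3-yl]oxy}dimethylsilane | CC1(C)OC(O[Si](C)(C)C)=CC[C@@H]1O[Si](C)(C)C(C)(C)C
A4 | alternative 1 | methyl (3S)-8-bromo-3-(tert-butyldimethylsilyloxy)-2,2-dimethylchromane-6-carboxylate | CC1(C)Oc2c(Br)cc(C(=O)OC)cc2C[C@@H]1O[Si](C)(C)C(C)(C)C
A5 | alternative 2 | (3S,4S)-8-benzyloxy-6-bromo-3,4-epoxy-2,2-dimethylchromane | CC1(C)Oc2c(OCc3ccccc3)cc(Br)cc2[C@@H]2O[C@H]12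
A6 | alternative 3 | 2-benzyloxy-4-bromo-1-({2-[(2S)-oxiran-2-yl]propan-2-yl}oxy)benzene | CC(C)(Oc1ccc(Br)cc1OCc1ccccc1)[C@@H]1CO1
A7 | alternative 3 | (3S)-8-benzyloxy-6-bromo-2,2-dimethylchroman-3-ol | CC1(C)Oc2c(OCc3ccccc3)cc(Br)cc2C[C@@H]1O
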